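## Structural features

The target is a cembranolide: a 14-membered carbocycle (C1–C14) cis-fused at C1/C14 to an α-methylene-γ-butyrolactone. Numbering used throughout: C15 is the lactone α-carbon on C1, C16 the carbonyl, C17 the exocyclic methylene, C18 the methyl on C4, C19 the methylene on C8, C20 the methyl on C12. Four contiguous stereocentres lie on one edge, C12 (methyl, S), C13 (acetoxy, R), C14 (lactone oxygen, R) and C1 (S); C12/C13 and C13/C14 are syn in the extended chain and the ring fusion is cis. Two remote elements complete the set: the allylic acetate carbon C7 (R) beside the C8=C19 methylene, and the trans trisubstituted oxirane C3/C4 (3R,4R). The fragile groups are the α-methylene lactone (Michael acceptor, enolisable precursor), the two acetates (one allylic), the acid-labile oxirane and the 1,1-disubstituted alkene. The real difficulty is closing the 14-membered ring while the C7 and C3/C4 elements stay in register with the lactone edge, without exposing the lactone to the ring-closing reagent. The key step uses the fact that O7 sits 1,3 to C5, the allylic carbon of the C3=C4 unit that later becomes the oxirane. A sulfur-stabilised allyl anion at C5 can therefore open a terminal C6–C7 oxirane of fixed configuration at its CH2 carbon, making C5–C6 and the macrocycle. The seco compound and the macrocycle were checked centre by centre against the target: C1, C12, C13 and C14 match, and C7 is (S) in the oxirane but (R) in the carbinol only because the CIP rank of C6 changes. No configurational correction is needed; what is changed is the masking of O13, O14 and C16.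

## Logic of the disconnections

38 ⇒ 37. The two C–O bonds of the C3/C4 oxirane are cut last. The oxirane is the most acid-sensitive group, and C3=C4 must exist earlier as part of the allyl anion. This removes two stereocentres. The forward step must be reagent-controlled on a trisubstituted E-alkene and must leave C8=C19 and C15=C17 alone; both are electron-poorer once O7 is acetylated.

37 ⇒ 36 ⇒ 35 ⇒ 32. The two acetyl C–O bonds are cut, the hydroxyls are exchanged for silyl ethers, and C15=C17 is cut. Acetates would not survive the enolate needed for methylenation, and the methylene lactone would not survive anything earlier. 32 has a single enolisable position. The forward step needs base-stable protection at O7 and O13.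

32 ⇒ 31 ⇒ 30 ⇒ 29 ⇒ 28. C16 is taken back from lactone to methyl acetal, the O7 silyl group is removed and the C5–S bond is restored. A lactone cannot face an organolithium, and sulfur is the handle for ring closure. This arrives at the direct product of the macrocyclisation. The forward demand is C–S cleavage that leaves C3=C4 in place and with E geometry.

28 ⇒ 27. C5–C6 is cut. This opens the 14-membered ring to a seco chain whose only electrophile is a terminal oxirane and whose only acidic site is the allylic, sulfur-bearing C5. The forward step needs α-alkylation, attack at the oxirane CH2 and high dilution.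

27 ⇒ 26 ⇒ 25 ⇒ 24 ⇒ 23. The O7–C6 oxirane bond is cut back to a 1,2-diol and the acetal back to the lactone. A single acid treatment in methanol can both release the C6/C7 diol from its acetonide and cap the lactol, so only one acetonide is ever present. The forward demand is primary-selective sulfonylation.

23 ⇒ 22 ⇒ 21 ⇒ 9 + 19. The C1–H bond is cut (restoring C1=C15), the O13 silyl group is removed, and then C13–C14 is cut. The butenolide acts first as the C14 nucleophile (through 20) and then as the template that sets C1 cis. This divides the molecule into two fragments of similar size. The forward steps need threo and Felkin selectivity in the aldol and hydride delivery anti to the C14 substituent.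

19 ⇒ 18 ⇒ 12 + 16. C8–C9 is cut. An sp2–sp3 coupling makes the 1,1-disubstituted alkene directly and separates the remote centres C7 and C12 into independent pieces. The forward step needs hydroboration of a terminal alkene (via 17) and a regiodefined enol triflate.

9 ⇒ 3 + 8. C1–C2 is cut as an alkenyl–allyl coupling. The forward step must couple at the primary allylic terminus with retention of E geometry.

12 ⇒ 11 ⇒ 10; 16 ⇒ 15 ⇒ 14 ⇒ 13; 8 ⇒ 7 ⇒ 6 ⇒ 5 ⇒ 4; 3 ⇒ 2 ⇒ 1. The remaining cuts are C11–C12 (auxiliary-controlled allylation setting C12), C8–C19 (methyl addition to the C7-bearing aldehyde), the C5–S and C2–Br bonds after allylic oxidation of the E-methyl group, and the C–Sn/C–Br bonds of the furanone. All end at commercial materials.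

## Other disconnections considered

Alternative 1: The cut is O14–C16 and C15–C16, with carbon monoxide as C16. In the forward step the macrocyclic ethynyl carbinol A1 (free 14-OH, ethynyl on C1) would be cyclocarbonylated with CO, PdCl2, SnCl2 and PPh3 to the methylene lactone A2. In its favour: carbonyl and exocyclic methylene arrive together, no enolate chemistry is needed, and no lactone has to be masked while the large ring is made. The conditions are neutral and should tolerate silyl ethers and isolated alkenes better than an organolithium does; on functional-group tolerance the alternative is the better. Against it here: the step closes only the five-membered ring, so A1 still needs its own macrocyclisation and its own control of the C1/C14 relationship, and it needs pressurised CO with a stoichiometric tin additive. A2 is the same compound as 35, so both plans share the last three steps. The alternative would save about four operations between ring closure and A2 (better on step economy there), but this is offset by the extra ring-forming step and the stereocontrolled route to A1. Overall length is judged equal.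

Alternative 2: The cut is C9–C10. Pd(PPh3)4 would ionise the allylic carbonate of the open-chain bis-sulfone A3, and the bis(phenylsulfonyl)methyl carbanion would attack the 2-substituted allyl unit to give macrocycle A4. In its favour: both allyl termini are CH2, so the regiochemistry is degenerate. The nucleophile is soft and the medium nearly neutral, so the lactone and even the C3/C4 oxirane can be present; on this point it is better than the chosen plan, which must mask the lactone. The reaction class is at least as dependable for 14-membered rings as the carbanion–oxirane closure. Against it here: two sulfonyl groups on C10 must be removed reductively afterwards in the presence of the oxirane, the lactone and an allylic silyl ether. No stereocentre is gained, the bis-sulfone and carbonate cost steps, and methylenation is still to come. Mechanistically it trades one C–S cleavage under dissolving metal (chosen plan) for two under comparable conditions on a more sensitive molecule. Step economy is similar or slightly worse.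

Alternative 3: The cut is C13–C14. BF3·OEt2 would make C14 of the 2-silyloxyfuran in the seco aldehyde A5 attack the C13 aldehyde on the same chain, giving the macrocyclic butenolide A6. In its favour: it is the intramolecular form of step 15 and would create the ring and two stereocentres in one operation, a larger gain per step than the chosen key step (named as better). It needs no sulfur and no dissolving metal, so C3=C4 is never part of an allyl anion, and the endgame is short. Against it here: threo and Felkin preferences would have to hold inside a macrocyclic transition state. A labile silyloxyfuran and an aldehyde must coexist on one chain at high dilution with a Lewis acid, so desilylation or oligomerisation could compete. The later conjugate reduction would then be governed by ring conformation rather than by simple anti approach. The chosen plan sets C13, C14 and C1 in the open chain, where the models are reliable, and buys C7 from the chiral pool, at the price of masking and unmasking the lactone. On step count the alternative would probably be shorter by three or four steps; on predictability of stereocontrol the chosen plan is stronger.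

Key step: step 21

Assumption: C16 (lactol or methyl acetal) and the sulfur-bearing C5 are carried as epimer mixtures because both are erased before the target; TBS means tert-butyldimethylsilyl and 9-BBN means 9-borabicyclo[3.3.1]nonane.

## Route

Step 1
Reactants: 1 tetronic acid
Product: 2 4-bromofuran-2(5H)-one
Conditions: (COBr)2, DMF (cat.), CH2Cl2, 0 °C to rt
Reagents that add atoms: oxalyl bromide, O=C(Br)C(=O)Br
Why: Vilsmeier-type activation of the vinylogous acid converts the enol OH into the vinylogous acyl bromide; the lactone is untouched.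

Step 2
Reactants: 2 4-bromofuran-2(5H)-one
Product: 3 4-(tributylstannyl)furan-2(5H)-one
Conditions: (Bu3Sn)2, Pd(PPh3)4 (cat.), THF, reflux
Reagents that add atoms: hexabutylditin, CCCC[Sn](CCCC)(CCCC)[Sn](CCCC)(CCCC)CCCC
Why: Palladium-catalysed stannylation of an activated alkenyl bromide (oxidative addition, Sn–Sn transmetalation, reductive elimination) gives the β-stannyl butenolide needed for Stille coupling.

Step 3
Reactants: 4 prenyl acetate
Product: 5 (E)-4-hydroxy-3-methylbut-2-en-1-yl acetate
Conditions: SeO2 (cat.), t-BuOOH, CH2Cl2, rt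
Reagents that add atoms: tert-butyl hydroperoxide, CC(C)(C)OO
Why: Selenium dioxide allylic oxidation (ene reaction then [2,3]-shift) attacks the E-methyl group of a trisubstituted alkene selectively, which fixes the E geometry of the future C3=C4 bond.

Step 4
Reactants: 5 (E)-4-hydroxy-3-methylbut-2-en-1-yl acetate
Product: 6 (E)-3-methyl-4-(phenylsulfanyl)but-2-en-1-yl acetate
Conditions: PhSSPh, n-Bu3P, THF, rt
Reagents that add atoms: diphenyl disulfide, c1ccc(cc1)SSc1ccccc1
Why: Hata thioetherification activates the primary allylic alcohol as an alkoxyphosphonium ion that thiolate displaces; the acetate at the other terminus is inert.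

Step 5
Reactants: 6 (E)-3-methyl-4-(phenylsulfanyl)but-2-en-1-yl acetate
Product: 7 (E)-3-methyl-4-(phenylsulfanyl)but-2-en-1-ol
Conditions: K2CO3, MeOH, rt
Reagents that add atoms: none
Why: Base-catalysed transesterification removes the acetate; the sulfide and the alkene geometry are unaffected.

Step 6
Reactants: 7 (E)-3-methyl-4-(phenylsulfanyl)but-2-en-1-ol
Product: 8 (E)-(4-bromo-2-methylbut-2-en-1-yl)(phenyl)sulfane
Conditions: CBr4, PPh3, CH2Cl2, 0 °C
Reagents that add atoms: carbon tetrabromide, BrC(Br)(Br)Br
Why: Appel bromination of a primary allylic alcohol proceeds by SN2 at the primary carbon without allylic transposition at low temperature; the bromide is used at once.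

Step 7
Reactants: 3 4-(tributylstannyl)furan-2(5H)-one; 8 (E)-(4-bromo-2-methylbut-2-en-1-yl)(phenyl)sulfane
Product: 9 4-[(E)-3-methyl-4-(phenylsulfanyl)but-2-en-1-yl]furan-2(5H)-one
Conditions: Pd2(dba)3 (cat.), AsPh3, THF, 60 °C
Reagents that add atoms: none
Why: Stille coupling of the alkenylstannane with the allylic bromide forms C1–C2 at the primary allyl terminus; syn/anti exchange at the fully substituted terminus is slow, so the E geometry should be kept.

Step 8
Reactants: 10 (R)-4-benzyl-3-propanoyloxazolidin-2-one
Product: 11 (R)-4-benzyl-3-[(S)-2-methylpent-4-enoyl]oxazolidin-2-one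
Conditions: NaN(SiMe3)2, THF, −78 °C; allyl iodide, −78 to −45 °C
Reagents that add atoms: allyl iodide, C=CCI
Why: Evans alkylation: the chelated Z-enolate is allylated on the face opposite the benzyl group, which sets C12 (S) under auxiliary control.

Step 9
Reactants: 11 (R)-4-benzyl-3-[(S)-2-methylpent-4-enoyl]oxazolidin-2-one
Product: 12 (S)-2-methylpent-4-en-1-ol
Conditions: LiBH4, H2O (1 equiv), Et2O, 0 °C
Reagents that add atoms: none
Why: Reductive cleavage of the imide gives the primary alcohol without touching the α-stereocentre and releases the auxiliary for recovery.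

Step 10
Reactants: 13 (R)-2,2-dimethyl-1,3-dioxolane-4-carbaldehyde
Product: 14 1-[(4R)-2,2-dimethyl-1,3-dioxolan-4-yl]ethan-1-ol (both carbinol epimers)
Conditions: MeMgBr, THF, −78 to 0 °C
Reagents that add atoms: methylmagnesium bromide, C[Mg]Br
Why: Grignard addition brings in the carbon that becomes C19; the new carbinol centre is oxidised in the next step, so its configuration is irrelevant.

Step 11
Reactants: 14 1-[(4R)-2,2-dimethyl-1,3-dioxolan-4-yl]ethan-1-ol
Product: 15 1-[(4R)-2,2-dimethyl-1,3-dioxolan-4-yl]ethan-1-one
Conditions: Dess–Martin periodinane, NaHCO3, CH2Cl2, 0 °C to rt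
Reagents that add atoms: none
Why: Buffered Dess–Martin oxidation gives the α-alkoxy methyl ketone under non-basic conditions, so the future C7 centre should not epimerise.

Step 12
Reactants: 15 1-[(4R)-2,2-dimethyl-1,3-dioxolan-4-yl]ethan-1-one
Product: 16 1-[(4R)-2,2-dimethyl-1,3-dioxolan-4-yl]ethenyl trifluoromethanesulfonate
Conditions: KN(SiMe3)2, THF, −78 °C; PhNTf2, −78 to 0 °C
Reagents that add atoms: N-phenylbis(trifluoromethanesulfonimide), O=S(=O)(N(c1ccccc1)S(=O)(=O)C(F)(F)F)C(F)(F)F
Why: Kinetic deprotonation occurs at the unhindered methyl group and not at the α-alkoxy methine; O-triflation then gives the terminal enol triflate that carries C8 and C19.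

Step 13
Reactants: 12 (S)-2-methylpent-4-en-1-ol; 16 enol triflate
Product: 18 (2S)-6-[(4S)-2,2-dimethyl-1,3-dioxolan-4-yl]-2-methylhept-6-en-1-ol, via bis-boron adduct 17 (not isolated)
Conditions: 9-BBN (2.2 equiv), THF, 0 °C to rt; then 16, Pd(dppf)Cl2 (cat.), AsPh3, Cs2CO3, DMF/H2O, rt
Reagents that add atoms: none
Why: Anti-Markovnikov hydroboration of the terminal alkene (one extra equivalent of borane is taken up by the hydroxyl) followed by B-alkyl Suzuki–Miyaura coupling with the enol triflate forms C8–C9 and the 1,1-disubstituted alkene in one operation; no stereocentre is involved.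

Step 14
Reactants: 18 (2S)-6-[(4S)-2,2-dimethyl-1,3-dioxolan-4-yl]-2-methylhept-6-en-1-ol
Product: 19 (2S)-6-[(4S)-2,2-dimethyl-1,3-dioxolan-4-yl]-2-methylhept-6-enal
Conditions: Dess–Martin periodinane, NaHCO3, CH2Cl2, 0 °C to rt
Reagents that add atoms: none
Why: Buffered Dess–Martin oxidation gives the α-methyl aldehyde without epimerising C12 or cleaving the acetonide; the aldehyde is used directly.

Step 15
Reactants: 9 4-[(E)-3-methyl-4-(phenylsulfanyl)but-2-en-1-yl]furan-2(5H)-one; 19 aldehyde
Product: 21 (5R)-5-[(1R,2S)-6-[(4S)-2,2-dimethyl-1,3-dioxolan-4-yl]-1-hydroxy-2-methylhept-6-en-1-yl]-4-[(2E)-3-methyl-4-(phenylsulfanyl)but-2-en-1-yl]furan-2(5H)-one, via silyloxyfuran 20 (not isolated)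
Conditions: TBSOTf (1.0 equiv), Et3N (1.05 equiv), CH2Cl2, 0 °C; then 19, BF3·OEt2, −78 °C
Reagents that add atoms: none
Why: Vinylogous Mukaiyama aldol: the aromatic 2-silyloxyfuran attacks the BF3-activated aldehyde through C14 in an open transition state, which should favour the threo (13,14-syn) adduct. Felkin–Anh addition to the α-methyl aldehyde should give the 12,13-syn relationship, so C13 (R) and C14 (R) arise together; minor diastereomers are removed by chromatography here.

Step 16
Reactants: 21 aldol adduct
Product: 22 (5R)-5-[(1R,2S)-1-(tert-butyldimethylsilyloxy)-6-[(4S)-2,2-dimethyl-1,3-dioxolan-4-yl]-2-methylhept-6-en-1-yl]-4-[(2E)-3-methyl-4-(phenylsulfanyl)but-2-en-1-yl]furan-2(5H)-one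
Conditions: TBSCl, imidazole, DMAP (cat.), DMF, rt
Reagents that add atoms: tert-butyldimethylsilyl chloride, CC(C)(C)[Si](C)(C)Cl
Why: Silylation with a weak base avoids enolising the butenolide at C14. The bulky ether distinguishes O13 from O14 for the rest of the route and prevents hydroxyl-directed hydride delivery in the next step.

Step 17
Reactants: 22 silylated butenolide
Product: 23 (4S,5R)-5-[(1R,2S)-1-(tert-butyldimethylsilyloxy)-6-[(4S)-2,2-dimethyl-1,3-dioxolan-4-yl]-2-methylhept-6-en-1-yl]-4-[(2E)-3-methyl-4-(phenylsulfanyl)but-2-en-1-yl]oxolan-2-one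
Conditions: Cu(OAc)2·H2O (cat.), 1,2-bis(diphenylphosphino)benzene (cat.), (EtO)2MeSiH, t-BuOH, toluene, rt
Reagents that add atoms: none
Why: Ligated copper hydride conjugate reduction adds hydride to C1 from the face opposite the bulky C14 substituent, so the C2 chain ends cis to C13 and C1 is set as S. Isolated alkenes and the sulfide are not reduced, unlike with nickel boride or hydrogenation.

Step 18
Reactants: 23 cis-lactone
Product: 24 (4S,5R)-5-[(1R,2S)-1-(tert-butyldimethylsilyloxy)-6-[(4S)-2,2-dimethyl-1,3-dioxolan-4-yl]-2-methylhept-6-en-1-yl]-4-[(2E)-3-methyl-4-(phenylsulfanyl)but-2-en-1-yl]oxolan-2-ol (both lactol epimers)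
Conditions: i-Bu2AlH, CH2Cl2, −78 °C
Reagents that add atoms: none
Why: Low-temperature hydride reduction stops at the stable aluminium lactolate, which gives the lactol on work-up; C16 is now at the aldehyde oxidation level and still tied to O14.

Step 19
Reactants: 24 lactol
Product: 25 (2S,7S,8R)-8-(tert-butyldimethylsilyloxy)-8-[(2R,3S)-5-methoxy-3-[(2E)-3-methyl-4-(phenylsulfanyl)but-2-en-1-yl]oxolan-2-yl]-7-methyl-3-methylideneoctane-1,2-diol (both acetal epimers)
Conditions: PPTS (cat.), MeOH, 40 °C
Reagents that add atoms: methanol, CO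
Why: One mild acid treatment converts the lactol into its methyl acetal through the oxocarbenium ion and removes the terminal acetonide by transacetalisation; the hindered secondary silyl ether should survive.

Step 20
Reactants: 25 acetal diol
Product: 27 tert-butyl{[(1R,2S)-1-[(2R,3S)-5-methoxy-3-[(2E)-3-methyl-4-(phenylsulfanyl)but-2-en-1-yl]oxolan-2-yl]-2-methyl-6-[(2S)-oxiran-2-yl]hept-6-en-1-yl]oxy}dimethylsilane (both acetal epimers), via primary tosylate 26 (not isolated)
Conditions: TsCl, Bu2SnO (cat.), Et3N, CH2Cl2, 0 °C; then K2CO3, MeOH, rt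
Reagents that add atoms: none
Why: Tin-catalysed sulfonylation selects the primary hydroxyl of the 1,2-diol; the C7 alkoxide then displaces the tosylate at C6, so the C7–O bond is never broken and the glyceraldehyde configuration is retained.

Step 21
Reactants: 27 seco epoxy allylic sulfide
Product: 28 (1S,3E,7R,12S,13R,14R)-13-(tert-butyldimethylsilyloxy)-16-methoxy-5-(phenylsulfanyl)-14,16-epoxycembra-3,8(19)-dien-7-ol (C5 and C16 epimers)
Conditions: n-BuLi (1.1 equiv), DABCO, THF, −78 to −20 °C, slow addition of 27 to high dilution; then H2O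
Reagents that add atoms: none
Why: n-BuLi removes a proton from C5, the only carbon that is both allylic and α to sulfur, and the lithiated allyl sulfide attacks the unsubstituted oxirane carbon C6 in an SN2 opening that forms C5–C6 and releases the C7 alkoxide. The closest known reaction type is the intramolecular alkylation of lithiated allylic phenyl sulfides by terminal epoxides used to form 14-membered terpenoid rings. The 14-membered ring closes in exo mode (14-exo-tet), with the oxirane oxygen ending outside the ring as the C7 hydroxyl. No stereocentre is set under control: C7 keeps the configuration of the oxirane because only C6 is attacked, and C5 forms as both epimers and is erased in step 22. Three selectivities are needed. α- over γ-alkylation is secured by the lithium contact ion pair in THF with DABCO and by the alkyl substituent on the γ-carbon C3. Attack at C6 rather than SN2′ attack at C19 is favoured by the unhindered primary oxirane carbon and lithium coordination to the oxirane oxygen. Ring closure over oligomerisation is secured by slow addition at high dilution. The lactone is present only as a methyl acetal and O13 as a silyl ether, so the oxirane is the sole electrophile and no other acidic site competes.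

Step 22
Reactants: 28 macrocyclic hydroxy sulfide
Product: 29 (1S,3E,7R,12S,13R,14R)-13-(tert-butyldimethylsilyloxy)-16-methoxy-14,16-epoxycembra-3,8(19)-dien-7-ol (C16 epimers)
Conditions: Li, EtNH2, THF, −78 °C, short contact; then H2O
Reagents that add atoms: none
Why: Dissolving-metal cleavage of the allylic C–S bond gives an allyl anion that should be protonated at C5 by the neighbouring C7 hydroxyl through a six-membered transition state, keeping C3=C4 in place and E. The acetal, the silyl ether and the unconjugated alkenes are inert at −78 °C, and both C5 epimers converge.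

Step 23
Reactants: 29 macrocyclic alcohol
Product: 30 (1S,3E,7R,12S,13R,14R)-7,13-bis(tert-butyldimethylsilyloxy)-16-methoxy-14,16-epoxycembra-3,8(19)-diene (C16 epimers)
Conditions: TBSCl, imidazole, DMAP (cat.), DMF, 40 °C
Reagents that add atoms: tert-butyldimethylsilyl chloride, CC(C)(C)[Si](C)(C)Cl
Why: Standard silylation of the allylic secondary alcohol; a silyl chloride with imidazole is chosen because silyl triflates can ionise the methyl acetal.

Step 24
Reactants: 30 bis-silyl acetal
Product: 31 (1S,3E,7R,12S,13R,14R)-7,13-bis(tert-butyldimethylsilyloxy)-14,16-epoxycembra-3,8(19)-dien-16-ol (lactol epimers)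
Conditions: AcOH/THF/H2O (3:1:1), rt
Reagents that add atoms: water, O
Why: The 2-methoxytetrahydrofuran hydrolyses readily through its oxocarbenium ion under conditions that secondary silyl ethers tolerate; the lactol cannot change ring size because O13 is still silylated.

Step 25
Reactants: 31 lactol
Product: 32 (1S,3E,7R,12S,13R,14R)-7,13-bis(tert-butyldimethylsilyloxy)cembra-3,8(19)-dien-16,14-olide
Conditions: tetrapropylammonium perruthenate (cat.), N-methylmorpholine N-oxide, 4 Å molecular sieves, CH2Cl2, rt
Reagents that add atoms: none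
Why: Ley–Griffith oxidation of the lactol gives the cis-fused γ-lactone under neutral conditions; no free hydroxyl or sulfide remains to compete.

Step 26
Reactants: 32 saturated lactone
Product: 35 (1S,3E,7R,12S,13R,14R)-7,13-bis(tert-butyldimethylsilyloxy)cembra-3,8(19),15(17)-trien-16,14-olide, via Mannich base 33 (not isolated), via ammonium iodide 34 (not isolated)
Conditions: LiN(i-Pr)2, THF, −78 °C; Me2N=CH2 iodide, −78 °C to rt; MeI, rt; aq. NaHCO3, rt
Reagents that add atoms: dimethylmethyleneammonium iodide (Eschenmoser's salt), C=[N+](C)C.[I-]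
Why: The lactone has one enolisable position (C15); Mannich reaction of its lithium enolate with Eschenmoser's salt, N-methylation and base-induced elimination of trimethylamine install C17 as the exocyclic methylene. Both hydroxyls are silyl ethers, so no alkoxide can open or transpose the lactone.

Step 27
Reactants: 35 bis-silyl methylene lactone
Product: 36 (1S,3E,7R,12S,13R,14R)-7,13-dihydroxycembra-3,8(19),15(17)-trien-16,14-olide
Conditions: HF·pyridine, pyridine, THF, 0 °C to rt
Reagents that add atoms: none
Why: Buffered fluoride cleaves both secondary silyl ethers without the basic conditions that would add to the methylene lactone; the oxirane is not yet present.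

Step 28
Reactants: 36 diol
Product: 37 (1S,3E,7R,12S,13R,14R)-7,13-diacetoxycembra-3,8(19),15(17)-trien-16,14-olide
Conditions: Ac2O, pyridine, DMAP (cat.), CH2Cl2, rt
Reagents that add atoms: acetic anhydride, CC(=O)OC(C)=O
Why: Nucleophile-catalysed acylation esterifies both secondary hydroxyls; the allylic acetate formed at C7 also lowers the electron density of C8=C19 before the epoxidation.

Step 29
Reactants: 37 diacetate
Product: 38 (1S,3R,4R,7R,12S,13R,14R)-7,13-diacetoxy-3,4-epoxycembra-8(19),15(17)-dien-16,14-olide (target)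
Conditions: Shi ketone from D-fructose (0.3 equiv), KHSO5 (as 2KHSO5·KHSO4·K2SO4), K2CO3, Bu4NHSO4, MeCN/CH2(OMe)2, aq. Na2B4O7/Na2EDTA buffer, 0 °C
Reagents that add atoms: potassium peroxymonosulfate, [K+].[O-]S(=O)(=O)OO
Why: Shi epoxidation: the chiral dioxirane transfers oxygen through a spiro transition state, which for trans and trisubstituted alkenes with the D-fructose-derived ketone gives the (R,R) sense required at C3/C4. The electron-rich trisubstituted alkene should react well before the acetate-deactivated C8=C19 and the electron-poor C15=C17.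

## Compound list

1 | tetronic acid (furan-2,4(3H,5H)-dione) | O=C1CC(=O)CO1 | starting material
2 | 4-bromofuran-2(5H)-one | O=C1C=C(Br)CO1 | intermediate
3 | 4-(tributylstannyl)furan-2(5H)-one | CCCC[Sn](CCCC)(CCCC)C1=CC(=O)OC1 | intermediate
4 | prenyl acetate (3-methylbut-2-en-1-yl acetate) | CC(C)=CCOC(C)=O | starting material
5 | (E)-4-hydroxy-3-methylbut-2-en-1-yl acetate | CC(=O)OC/C=C(C)/CO | intermediate
6 | (E)-3-methyl-4-(phenylsulfanyl)but-2-en-1-yl acetate | CC(=O)OC/C=C(C)/CSc1ccccc1 | intermediate
7 | (E)-3-methyl-4-(phenylsulfanyl)but-2-en-1-ol | OC/C=C(C)/CSc1ccccc1 | intermediate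
8 | (E)-(4-bromo-2-methylbut-2-en-1-yl)(phenyl)sulfane | BrC/C=C(C)/CSc1ccccc1 | intermediate
9 | 4-[(E)-3-methyl-4-(phenylsulfanyl)but-2-en-1-yl]furan-2(5H)-one | O=C1C=C(C/C=C(C)/CSc2ccccc2)CO1 | intermediate
10 | (R)-4-benzyl-3-propanoyloxazolidin-2-one | CCC(=O)N1[C@H](Cc2ccccc2)COC1=O | starting material
11 | (R)-4-benzyl-3-[(S)-2-methylpent-4-enoyl]oxazolidin-2-one | C=CC[C@H](C)C(=O)N1[C@H](Cc2ccccc2)COC1=O | intermediate
12 | (S)-2-methylpent-4-en-1-ol | C=CC[C@H](C)CO | intermediate
13 | (R)-2,2-dimethyl-1,3-dioxolane-4-carbaldehyde | O=C[C@H]1COC(C)(C)O1 | starting material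
14 | 1-[(4R)-2,2-dimethyl-1,3-dioxolan-4-yl]ethan-1-ol (carbinol epimers) | CC(O)[C@H]1COC(C)(C)O1 | intermediate
15 | 1-[(4R)-2,2-dimethyl-1,3-dioxolan-4-yl]ethan-1-one | CC(=O)[C@H]1COC(C)(C)O1 | intermediate
16 | 1-[(4R)-2,2-dimethyl-1,3-dioxolan-4-yl]ethenyl trifluoromethanesulfonate | C=C(OS(=O)(=O)C(F)(F)F)[C@H]1COC(C)(C)O1 | intermediate
17 | 9-{(4S)-5-[(9-borabicyclo[3.3.1]nonan-9-yl)oxy]-4-methylpentyl}-9-borabicyclo[3.3.1]nonane | C(CC[C@H](C)COB1C2CCCC1CCC2)B1C2CCCC1CCC2 | intermediate (not isolated)
18 | (2S)-6-[(4S)-2,2-dimethyl-1,3-dioxolan-4-yl]-2-methylhept-6-en-1-ol | C=C(CCC[C@H](C)CO)[C@H]1COC(C)(C)O1 | intermediate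
19 | (2S)-6-[(4S)-2,2-dimethyl-1,3-dioxolan-4-yl]-2-methylhept-6-enal | C=C(CCC[C@H](C)C=O)[C@H]1COC(C)(C)O1 | intermediate
20 | tert-butyl(dimethyl)({4-[(E)-3-methyl-4-(phenylsulfanyl)but-2-en-1-yl]furan-2-yl}oxy)silane | CC(C)(C)[Si](C)(C)Oc1cc(C/C=C(C)/CSc2ccccc2)co1 | intermediate (not isolated)
21 | (5R)-5-[(1R,2S)-6-[(4S)-2,2-dimethyl-1,3-dioxolan-4-yl]-1-hydroxy-2-methylhept-6-en-1-yl]-4-[(2E)-3-methyl-4-(phenylsulfanyl)but-2-en-1-yl]furan-2(5H)-one | C=C(CCC[C@H](C)[C@@H](O)[C@@H]1OC(=O)C=C1C/C=C(C)/CSc1ccccc1)[C@H]1COC(C)(C)O1 | intermediate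
22 | (5R)-5-[(1R,2S)-1-(tert-butyldimethylsilyloxy)-6-[(4S)-2,2-dimethyl-1,3-dioxolan-4-yl]-2-methylhept-6-en-1-yl]-4-[(2E)-3-methyl-4-(phenylsulfanyl)but-2-en-1-yl]furan-2(5H)-one | C=C(CCC[C@H](C)[C@@H](O[Si](C)(C)C(C)(C)C)[C@@H]1OC(=O)C=C1C/C=C(C)/CSc1ccccc1)[C@H]1COC(C)(C)O1 | intermediate
23 | (4S,5R)-5-[(1R,2S)-1-(tert-butyldimethylsilyloxy)-6-[(4S)-2,2-dimethyl-1,3-dioxolan-4-yl]-2-methylhept-6-en-1-yl]-4-[(2E)-3-methyl-4-(phenylsulfanyl)but-2-en-1-yl]oxolan-2-one | C=C(CCC[C@H](C)[C@@H](O[Si](C)(C)C(C)(C)C)[C@@H]1OC(=O)C[C@@H]1C/C=C(C)/CSc1ccccc1)[C@H]1COC(C)(C)O1 | intermediate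
24 | (4S,5R)-5-[(1R,2S)-1-(tert-butyldimethylsilyloxy)-6-[(4S)-2,2-dimethyl-1,3-dioxolan-4-yl]-2-methylhept-6-en-1-yl]-4-[(2E)-3-methyl-4-(phenylsulfanyl)but-2-en-1-yl]oxolan-2-ol (lactol epimers) | C=C(CCC[C@H](C)[C@@H](O[Si](C)(C)C(C)(C)C)[C@@H]1OC(O)C[C@@H]1C/C=C(C)/CSc1ccccc1)[C@H]1COC(C)(C)O1 | intermediate
25 | (2S,7S,8R)-8-(tert-butyldimethylsilyloxy)-8-[(2R,3S)-5-methoxy-3-[(2E)-3-methyl-4-(phenylsulfanyl)but-2-en-1-yl]oxolan-2-yl]-7-methyl-3-methylideneoctane-1,2-diol (acetal epimers) | C=C(CCC[C@H](C)[C@@H](O[Si](C)(C)C(C)(C)C)[C@@H]1OC(OC)C[C@@H]1C/C=C(C)/CSc1ccccc1)[C@H](O)CO | intermediate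
26 | 1-O-(4-methylbenzenesulfonyl) derivative of 25 (primary tosylate, C7 hydroxyl free) | C=C(CCC[C@H](C)[C@@H](O[Si](C)(C)C(C)(C)C)[C@@H]1OC(OC)C[C@@H]1C/C=C(C)/CSc1ccccc1)[C@H](O)COS(=O)(=O)c1ccc(C)cc1 | intermediate (not isolated)
27 | tert-butyl{[(1R,2S)-1-[(2R,3S)-5-methoxy-3-[(2E)-3-methyl-4-(phenylsulfanyl)but-2-en-1-yl]oxolan-2-yl]-2-methyl-6-[(2S)-oxiran-2-yl]hept-6-en-1-yl]oxy}dimethylsilane (acetal epimers; key-step precursor) | C=C(CCC[C@H](C)[C@@H](O[Si](C)(C)C(C)(C)C)[C@@H]1OC(OC)C[C@@H]1C/C=C(C)/CSc1ccccc1)[C@H]1CO1 | intermediate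
28 | (1S,3E,7R,12S,13R,14R)-13-(tert-butyldimethylsilyloxy)-16-methoxy-5-(phenylsulfanyl)-14,16-epoxycembra-3,8(19)-dien-7-ol (C5 and C16 epimers; key-step product) | C=C1CCC[C@H](C)[C@@H](O[Si](C)(C)C(C)(C)C)[C@@H]2OC(OC)C[C@@H]2C/C=C(C)/C(Sc2ccccc2)C[C@H]1O | intermediate
29 | (1S,3E,7R,12S,13R,14R)-13-(tert-butyldimethylsilyloxy)-16-methoxy-14,16-epoxycembra-3,8(19)-dien-7-ol (C16 epimers) | C=C1CCC[C@H](C)[C@@H](O[Si](C)(C)C(C)(C)C)[C@@H]2OC(OC)C[C@@H]2C/C=C(C)/CC[C@H]1O | intermediate
30 | (1S,3E,7R,12S,13R,14R)-7,13-bis(tert-butyldimethylsilyloxy)-16-methoxy-14,16-epoxycembra-3,8(19)-diene (C16 epimers) | C=C1CCC[C@H](C)[C@@H](O[Si](C)(C)C(C)(C)C)[C@@H]2OC(OC)C[C@@H]2C/C=C(C)/CC[C@H]1O[Si](C)(C)C(C)(C)C | intermediate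
31 | (1S,3E,7R,12S,13R,14R)-7,13-bis(tert-butyldimethylsilyloxy)-14,16-epoxycembra-3,8(19)-dien-16-ol (lactol epimers) | C=C1CCC[C@H](C)[C@@H](O[Si](C)(C)C(C)(C)C)[C@@H]2OC(O)C[C@@H]2C/C=C(C)/CC[C@H]1O[Si](C)(C)C(C)(C)C | intermediate
32 | (1S,3E,7R,12S,13R,14R)-7,13-bis(tert-butyldimethylsilyloxy)cembra-3,8(19)-dien-16,14-olide | C=C1CCC[C@H](C)[C@@H](O[Si](C)(C)C(C)(C)C)[C@@H]2OC(=O)C[C@@H]2C/C=C(C)/CC[C@H]1O[Si](C)(C)C(C)(C)C | intermediate
33 | 15-[(dimethylamino)methyl] derivative of 32 (C15 epimers) | C=C1CCC[C@H](C)[C@@H](O[Si](C)(C)C(C)(C)C)[C@@H]2OC(=O)C(CN(C)C)[C@@H]2C/C=C(C)/CC[C@H]1O[Si](C)(C)C(C)(C)C | intermediate (not isolated)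
34 | 15-[(trimethylammonio)methyl] derivative of 32, iodide salt | C=C1CCC[C@H](C)[C@@H](O[Si](C)(C)C(C)(C)C)[C@@H]2OC(=O)C(C[N+](C)(C)C)[C@@H]2C/C=C(C)/CC[C@H]1O[Si](C)(C)C(C)(C)C.[I-] | intermediate (not isolated)
35 | (1S,3E,7R,12S,13R,14R)-7,13-bis(tert-butyldimethylsilyloxy)cembra-3,8(19),15(17)-trien-16,14-olide | C=C1CCC[C@H](C)[C@@H](O[Si](C)(C)C(C)(C)C)[C@@H]2OC(=O)C(=C)[C@@H]2C/C=C(C)/CC[C@H]1O[Si](C)(C)C(C)(C)C | intermediate
36 | (1S,3E,7R,12S,13R,14R)-7,13-dihydroxycembra-3,8(19),15(17)-trien-16,14-olide | C=C1CCC[C@H](C)[C@@H](O)[C@@H]2OC(=O)C(=C)[C@@H]2C/C=C(C)/CC[C@H]1O | intermediate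
37 | (1S,3E,7R,12S,13R,14R)-7,13-diacetoxycembra-3,8(19),15(17)-trien-16,14-olide | C=C1CCC[C@H](C)[C@@H](OC(C)=O)[C@@H]2OC(=O)C(=C)[C@@H]2C/C=C(C)/CC[C@H]1OC(C)=O | intermediate
38 | (1S,3R,4R,7R,12S,13R,14R)-7,13-diacetoxy-3,4-epoxycembra-8(19),15(17)-dien-16,14-olide (CNP0323853.1) | C=C1CCC[C@H](C)[C@@H](OC(C)=O)[C@@H]2OC(=O)C(=C)[C@@H]2C[C@H]2O[C@]2(C)CC[C@H]1OC(C)=O | target

## Step count and least certain steps

Total: 29 steps. Longest linear sequence: 20 steps (steps 3–7 and 15–29, from 4 to 38).

Step 21 (key step). The processes most likely to interfere are bimolecular alkylation leading to oligomers, allylic attack at C19 of the vinyl oxirane (a 13-membered isomer), alkylation through the γ-carbon C3, and base-induced isomerisation of the oxirane by the organolithium. Fallback: the same bond is made with a sulfonyl-stabilised allyl anion. Starting from 27, the sulfur is oxidised with tetrapropylammonium perruthenate and N-methylmorpholine N-oxide to the allylic sulfone epoxide F1. F1 is deprotonated with LiN(SiMe3)2 in THF at high dilution; this anion is formed with a non-nucleophilic amide base, reacts only through its α-carbon and is softer toward the oxirane CH2, and should close to the macrocyclic hydroxy sulfone F2. Cleavage of the C–S bond of F2 with Li/EtNH2 at −78 °C, as in step 22, returns to the route at 29.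

Step 15. The α-methyl and α-methylene groups of 19 differ little in size, so discrimination between the aldehyde faces may be incomplete, and the threo preference rests on an open transition state. In addition, BF3 may cause loss of the allylic acetonide or an intramolecular ene-type reaction of 19, eroding the yield. Fallback: the order of fragment union is changed so that the acid-labile C6–C8 unit stays out of the aldol and the diastereomers are separated on a small compound. Starting from 12, Dess–Martin oxidation gives (S)-2-methylpent-4-enal F3. Its BF3-promoted aldol with 9 (through 20) gives (5R)-5-[(1R,2S)-1-hydroxy-2-methylpent-4-en-1-yl]-4-[(2E)-3-methyl-4-(phenylsulfanyl)but-2-en-1-yl]furan-2(5H)-one F4. Silylation as in step 16 gives its tert-butyldimethylsilyl ether F5, and copper hydride reduction as in step 17 gives the cis-lactone with a terminal alkene F6. Hydroboration of F6 with 9-BBN and Suzuki–Miyaura coupling with 16 under the conditions of step 13 returns to the route at 23.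

Step 22. The delocalised allyl anion may be protonated at C3 instead of C5, moving the double bond to C4=C5. The E geometry may be partly lost, and prolonged contact may reduce C8=C19. Fallback: the sulfur is removed by two allylic transpositions that cancel. Starting from 28, Bu3SnH with AIBN in toluene at 80 °C should give, by radical SH2′ substitution, the allylstannane F7 (3-tributylstannyl, double bond at C4=C5). Protodestannylation of F7 with HCl in MeOH at 0 °C (SE2′) places hydrogen on C5 and returns the double bond to C3=C4, rejoining the route at 29.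

Step 29. The macrocycle may expose one face of C3=C4 so strongly that catalyst control is overridden, giving poor facial selectivity. Oxygen transfer to C8=C19 and hydrolysis of the acetates or the lactone at the basic pH are further risks. Fallback: oxygen is delivered by anti addition followed by closure, which places it on the face opposite to the one that electrophiles prefer. Starting from 37, N-bromosuccinimide in aqueous THF at 0 °C gives the (3S,4R)-3-bromo-4-hydroxy compound F8 (bromine on the secondary C3, hydroxyl on the tertiary C4). DBU in toluene then closes the oxirane with inversion at C3, returning to the route at 38. This fallback is substrate-controlled and is the right choice when direct epoxidation favours the wrong face.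

## Further compounds

F1 | step 21 | sulfone analogue of 27: tert-butyl{[(1R,2S)-1-[(2R,3S)-5-methoxy-3-[(2E)-3-methyl-4-(phenylsulfonyl)but-2-en-1-yl]oxolan-2-yl]-2-methyl-6-[(2S)-oxiran-2-yl]hept-6-en-1-yl]oxy}dimethylsilane | C=C(CCC[C@H](C)[C@@H](O[Si](C)(C)C(C)(C)C)[C@@H]1OC(OC)C[C@@H]1C/C=C(C)/CS(=O)(=O)c1ccccc1)[C@H]1CO1
F2 | step 21 | (1S,3E,7R,12S,13R,14R)-13-(tert-butyldimethylsilyloxy)-16-methoxy-5-(phenylsulfonyl)-14,16-epoxycembra-3,8(19)-dien-7-ol (C5 and C16 epimers) | C=C1CCC[C@H](C)[C@@H](O[Si](C)(C)C(C)(C)C)[C@@H]2OC(OC)C[C@@H]2C/C=C(C)/C(S(=O)(=O)c2ccccc2)C[C@H]1O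
F3 | step 15 | (S)-2-methylpent-4-enal | C=CC[C@H](C)C=O
F4 | step 15 | (5R)-5-[(1R,2S)-1-hydroxy-2-methylpent-4-en-1-yl]-4-[(2E)-3-methyl-4-(phenylsulfanyl)but-2-en-1-yl]furan-2(5H)-one | C=CC[C@H](C)[C@@H](O)[C@@H]1OC(=O)C=C1C/C=C(C)/CSc1ccccc1
F5 | step 15 | (5R)-5-[(1R,2S)-1-(tert-butyldimethylsilyloxy)-2-methylpent-4-en-1-yl]-4-[(2E)-3-methyl-4-(phenylsulfanyl)but-2-en-1-yl]furan-2(5H)-one | C=CC[C@H](C)[C@@H](O[Si](C)(C)C(C)(C)C)[C@@H]1OC(=O)C=C1C/C=C(C)/CSc1ccccc1
F6 | step 15 | (4S,5R)-5-[(1R,2S)-1-(tert-butyldimethylsilyloxy)-2-methylpent-4-en-1-yl]-4-[(2E)-3-methyl-4-(phenylsulfanyl)but-2-en-1-yl]oxolan-2-one | C=CC[C@H](C)[C@@H](O[Si](C)(C)C(C)(C)C)[C@@H]1OC(=O)C[C@@H]1C/C=C(C)/CSc1ccccc1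
F7 | step 22 | (1R,7R,12S,13R,14R)-13-(tert-butyldimethylsilyloxy)-16-methoxy-3-(tributylstannyl)-14,16-epoxycembra-4,8(19)-dien-7-ol (C3 and C16 epimers) | C=C1CCC[C@H](C)[C@@H](O[Si](C)(C)C(C)(C)C)[C@@H]2OC(OC)C[C@@H]2CC([Sn](CCCC)(CCCC)CCCC)C(C)=CC[C@H]1O
F8 | step 29 | (1S,3S,4R,7R,12S,13R,14R)-7,13-diacetoxy-3-bromo-4-hydroxycembra-8(19),15(17)-dien-16,14-olide | C=C1CCC[C@H](C)[C@@H](OC(C)=O)[C@@H]2OC(=O)C(=C)[C@@H]2C[C@H](Br)[C@](C)(O)CC[C@H]1OC(C)=O
A1 | alternative 1 | (1S,3E,7R,12S,13R,14R)-7,13-bis(tert-butyldimethylsilyloxy)-1-ethynyl-14-hydroxy macrocycle (14-membered ring, C3=C4 and C8=C19 alkenes; seco-lactone alkynol) | C=C1CCC[C@H](C)[C@@H](O[Si](C)(C)C(C)(C)C)[C@H](O)[C@H](C#C)C/C=C(C)/CC[C@H]1O[Si](C)(C)C(C)(C)C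
A2 | alternative 1 | (1S,3E,7R,12S,13R,14R)-7,13-bis(tert-butyldimethylsilyloxy)cembra-3,8(19),15(17)-trien-16,14-olide (identical with 35) | C=C1CCC[C@H](C)[C@@H](O[Si](C)(C)C(C)(C)C)[C@@H]2OC(=O)C(=C)[C@@H]2C/C=C(C)/CC[C@H]1O[Si](C)(C)C(C)(C)C
A3 | alternative 2 | open-chain C9 allylic methyl carbonate with C10 bis(phenylsulfonyl)methyl terminus, cis-lactone, C3/C4 oxirane and 7,13-bis(tert-butyldimethylsilyl) ethers | COC(=O)OCC(=C)[C@H](O[Si](C)(C)C(C)(C)C)CC[C@@]1(C)O[C@@H]1C[C@H]1CC(=O)O[C@H]1[C@H](O[Si](C)(C)C(C)(C)C)[C@@H](C)CC(S(=O)(=O)c1ccccc1)S(=O)(=O)c1ccccc1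
A4 | alternative 2 | (1S,3R,4R,7R,12S,13R,14R)-7,13-bis(tert-butyldimethylsilyloxy)-3,4-epoxy-10,10-bis(phenylsulfonyl)cembr-8(19)-en-16,14-olide | C=C1CC(S(=O)(=O)c2ccccc2)(S(=O)(=O)c2ccccc2)C[C@H](C)[C@@H](O[Si](C)(C)C(C)(C)C)[C@@H]2OC(=O)C[C@@H]2C[C@H]2O[C@]2(C)CC[C@H]1O[Si](C)(C)C(C)(C)C
A5 | alternative 3 | (2S,7R,10E)-7-(tert-butyldimethylsilyloxy)-12-[5-(tert-butyldimethylsilyloxy)furan-3-yl]-2,10-dimethyl-6-methylidenedodec-10-enal | CC(C)(C)[Si](C)(C)Oc1cc(C/C=C(C)/CC[C@@H](O[Si](C)(C)C(C)(C)C)C(=C)CCC[C@H](C)C=O)co1
A6 | alternative 3 | (3E,7R,12S,13R,14R)-7-(tert-butyldimethylsilyloxy)-13-hydroxycembra-1(15),3,8(19)-trien-16,14-olide | C=C1CCC[C@H](C)[C@@H](O)[C@@H]2OC(=O)C=C2C/C=C(C)/CC[C@H]1O[Si](C)(C)C(C)(C)C
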